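## Structural features

The target is a daucane-type sesquiterpenoid diester on a trans-fused bicyclo[5.3.0]dec-8-ene: a cyclopentane (C1–C5) and a cycloheptene (C1, C5–C10) share the C1–C5 bond, with C1 the methyl-bearing quaternary fusion carbon and C5 the fusion CH. Six stereocentres form one unbroken cluster (C10, C1, C2, C4, C5, C6; 1R,2R,4R,5S,6S,10R in this numbering). On the five-membered ring the C1 methyl, the C2 and C4 hydroxyls and the C5–C6 bond lie on one face (called α below), while the C1–C10 bond, the C4 isopropyl group and H5 lie on the other (β). The fragile parts are the two (Z)-2-methylbut-2-enoates (angelates), which go over to tiglates under basic or nucleophilic conditions and one of which is allylic, and the position of the trisubstituted C8=C9 alkene. In any ketone precursor the β-hydroxy carbonyl pairs O4/C6 and O2/C10 add the risk of retro-aldol cleavage and dehydration. The real difficulty is the quaternary C1 surrounded by three oxygenated stereogenic neighbours, the hindered tertiary carbinol C4, the trans ring fusion and the differentiation of four hydroxyls. The key step exploits the fact that the two ester-bearing carbons C6 and C10 are 1,4-related through C5–C1 (a dissonant pattern) and are both bonded to the three-carbon unit C7–C8–C9. If both are made acyl anion equivalents (1,3-dithianes on a trans-1,2-disubstituted cyclopentane), one 2-methylenepropane-1,3-diyl bis-electrophile closes the seven-membered ring and leaves on C8 an exocyclic methylene, the latent C8 methyl and C8=C9 alkene.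

## Logic of the disconnections

26 ⇒ 25 ⇒ 24. The O2–Si bond and then the two acyl C–O bonds at O6 and O10 are cut. The angelates are the most fragile groups and belong at the end. This leaves a diol whose only problems are skeletal. The forward acylation must esterify two hindered secondary hydroxyls without Z-to-E isomerisation, must not touch the tertiary O4–H, and needs O2 masked by a group that comes off last under non-basic conditions.

24 ⇒ 23 ⇒ 22 ⇒ 21. The C10–H bond, then the alkene position (C8=C9 back to exocyclic C8=CH2), then the C6–H bond are removed. This turns both carbinol carbons into acyl carbons and makes the C7–C8–C9 unit symmetrical, removing two stereocentres. The demand is on order and control: C6 must be reduced first, by delivery from the free O4–H, so that afterwards only C10 can draw the alkene into conjugation; C10 is then reduced under reagent control.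

21 ⇒ 19 (through 20). The two carbonyl groups are exchanged for 1,3-dithiane rings and O4–H for its trimethylsilyl ether. This is the change that allows polarity reversal at C6 and C10. The forward hydrolysis must not move the exocyclic alkene or damage the β-hydroxy ketone it liberates.

19 ⇒ 15 + 16. The bonds C6–C7 and C9–C10 are cut. Both are bonds from an acyl carbon to the same three-carbon unit, so one bis-electrophile replaces a stepwise ring construction, and the seven-membered ring, three carbons and the latent alkene are removed in one operation. The forward step needs two carbanions on adjacent ring carbons, the second at a neopentyl position, and C-alkylation that outruns intermolecular coupling.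

15 ⇒ 14 ⇒ 13. The O4–Si bond and the C4–isopropyl bond are cut. A tertiary carbinol next to a stereocentre is best made by addition to the ketone anti to the C5 substituent. The forward addition must beat enolisation and hydride transfer at a hindered ketone, and the silyl group must be put on last and be removable before any other.

13 ⇒ 12 ⇒ 9 (through 11 and 10). The C4 ketone goes back to the secondary alcohol, the four C–S bonds to two aldehydes, and the C6 aldehyde to a vinyl group (C6=C7). Both dithianes are installed before the tertiary carbinol exists, so that no aldehyde with a tertiary β-leaving group is ever formed. This requires orthogonal silyl ethers at O4 (labile) and O2 (robust).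

9 ⇒ 8 ⇒ 7 ⇒ 6. The O2–Si bond, the C10 aldehyde oxidation level and the C2–H bond are removed. C2 then becomes a ketone flanked by the quaternary C1, and C10 a hydroxymethyl group. The forward reduction must deliver hydride to the β face of C2, which only an intramolecular delivery from the β-oriented C10 hydroxyl can guarantee, and the primary alcohol must then be oxidised selectively.

6 ⇒ 4 (through 5). The bonds C5–C6 and C1–C10 are cut in a conjugate addition and enolate trapping retron. Two ring stereocentres, one quaternary, come from the single stereocentre of a cyclopentenone. The nucleophile must add anti to the C4 silyloxy group and the one-carbon electrophile anti to the new C5 substituent.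

4 ⇒ 3 ⇒ 2 ⇒ 1. The C1–CH3 bond, the C–I bond and the O–Si bond are cut, which leads to a commercial enantiopure hydroxy enone. The forward methylation must avoid basic conditions that would eliminate the β-silyloxy group.

## Other disconnections considered

Alternative 1: The cut is the fusion bond C1–C5, which opens both rings to the ten-membered carbocycle A2. A2 carries a cis C4,C5-epoxide, a C8=C9–C10(OSiEt3)=C1 silyl dienol ether, O6 as p-methoxybenzyl ether and O2 as silyl ether. In the forward direction BF3·OEt2 would activate the epoxide and the dienol ether would attack through C1 at C5 with inversion, closing the five- and seven-membered rings together to give the hydroxy enone A1.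
- In its favour: one step would create the quaternary C1, the trans fusion and the C4 carbinol stereospecifically. A1 already has the C6 oxygen in place and the C8=C9–C10=O enone; it corresponds to 23 with O6 protected. On late-stage redox economy this is the better plan, since neither the C6 reduction nor the alkene isomerisation is needed.
- Against it here: the whole burden moves into A2. A ten-membered ring with an enantiopure trisubstituted cis-epoxide, two oxygenated stereocentres and a dienol ether of defined regiochemistry and geometry needs a medium-ring closure, the least reliable ring size. The Lewis acid must open the epoxide at the secondary C5 although ionisation is easier at the tertiary C4, so hydride shift or elimination would compete. The dienol ether could also react through C8. The C1 configuration would depend only on the macrocycle conformation.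
- Comparison: structurally it closes two rings with one bond where the chosen step closes one ring with two bonds. Mechanistically the chosen double alkylation is more predictable, because it forms no stereocentre and its regiochemistry is degenerate. In step count, the saving at the end would probably be spent on making A2.

Alternative 2: The cut is C4–C5, a retro-aldol that opens the five-membered ring to the cycloheptanone A4. A4 bears the quaternary C1, the C10 silyloxy group, a C8 methyl group and the side chain C2(OSi)–C3–C4(=O)–isopropyl. In the forward direction MgBr2·OEt2 and a tertiary amine would enolise the C6 ketone toward C5 reversibly, and the enolate would add to the isopropyl ketone to give A3 as its magnesium aldolate.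
- In its favour: the hindered tertiary carbinol forms intramolecularly and under equilibrium control, which avoids adding a secondary organometallic to an enolisable ketone (step 10). On that point it is the better plan. The reagents are mild, and C6 arrives as a ketone ready for the same hydroxyl-directed reduction as in step 14, where the two plans are equal.
- Against it here: the reaction is reversible by design, so A3 forms only if the trans fusion with the α-hydroxyl at C4 is the thermodynamic minimum, which is uncertain for a hydroazulenone. The β-hydroxy ketone can revert or dehydrate on work-up. A4 needs three contiguous stereocentres (C10, C1, C2) set on a flexible seven-membered ring and an acyclic arm. A3 also has a saturated C8 with a stereocentre the target lacks, so the C8=C9 alkene would still have to be introduced through oxidation at C10 and dehydrogenation.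
- Comparison: the alternative is gentler at C4 and equal at C6, but weaker in stereocontrol of its precursor and clearly longer after the key step.

Alternative 3: Two bonds of the seven-membered ring, C1–C10 and C7–C8, are cut in a (4+3) sense, which leads to the silyloxyvinyl diazoacetate A6 and the 2-vinylcyclopentenone A7. In the forward direction Rh2(S-DOSP)4 (a divalent rhodium carboxylate) or its enantiomer would turn A6 into a vinylcarbenoid that cyclopropanates the vinyl group of A7. Heating would then take the cis-divinyl arrangement through a boat Cope rearrangement to A5.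
- In its favour: it is fully convergent and catalytic. The boat transition state would translate the (E)-enol ether geometry and the facial bias of the C2 silyloxy group into the C10 and C1 configurations in the ring-forming event itself. On convergence and on C10, which the chosen plan must set later by a separate reduction, this alternative is the better.
- Against it here: the alkene to be cyclopropanated is the vinyl group of a cross-conjugated, electron-poor dienone, a poor partner for an electrophilic carbenoid. A5 is also far from the target in oxidation pattern: the C8 ester must be reduced to a methyl group without moving the C8=C9 alkene; the C5=C6 enone alkene must be converted into C5–H (β) and C6–OH with both configurations still to be controlled; and the isopropyl group must still be added to the C4 ketone.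
- Comparison: the ring construction is the more stereochemically informative, but the route after it would be longer and less certain than the six steps that follow 19.

Key step: step 12

Remark: target numbering is used for every compound (in monocyclic intermediates C6 and C10 are the exocyclic carbons on C5 and C1); α is the face of the five-membered ring that carries the C1 methyl group and β the opposite face.

Remark: (R)-4-hydroxycyclopent-2-en-1-one (1) is taken as the commercial source of chirality; its stereocentre becomes C4 and is later replaced by the tertiary carbinol after it has set C5 and C1.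

Remark: the configurations of 15 and 19 were derived from the target centre by centre; C1, C2, C4 and C5 of 15 already have the target configuration and are not touched in step 12.

Remark: in step 16 the quaternary C1 is assumed to act as the large and the alkenyl C9 as the small substituent of the C10 ketone.

## Steps

Step 1
Reactants: 1 (R)-4-hydroxycyclopent-2-en-1-one
Product: 2 (R)-4-(triethylsilyloxy)cyclopent-2-en-1-one
Conditions: Et3SiCl, imidazole, CH2Cl2, 0 °C
Reagents that add atoms: triethylsilyl chloride, CC[Si](Cl)(CC)CC
Why: O-silylation of a secondary allylic alcohol; the triethylsilyl ether directs the later conjugate addition to the opposite face and can be removed in the presence of the tert-butyldimethylsilyl ether that will sit on O2.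

Step 2
Reactants: 2 (R)-4-(triethylsilyloxy)cyclopent-2-en-1-one
Product: 3 (R)-2-iodo-4-(triethylsilyloxy)cyclopent-2-en-1-one
Conditions: I2, pyridine/CH2Cl2 (1:1), 0 °C → rt
Reagents that add atoms: iodine, II
Why: α-iodination of the enone by conjugate addition of pyridine, iodination of the enolate and elimination (Baylis–Hillman-type addition–elimination); the stereocentre is not involved.

Step 3
Reactants: 3 (R)-2-iodo-4-(triethylsilyloxy)cyclopent-2-en-1-one
Product: 4 (R)-2-methyl-4-(triethylsilyloxy)cyclopent-2-en-1-one
Conditions: MeZnCl, Pd(PPh3)4 (5 mol%), THF, 0 °C → rt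
Reagents that add atoms: methylzinc chloride, C[Zn]Cl
Why: Negishi coupling of an α-iodoenone (oxidative addition to zerovalent palladium, transmetalation from zinc, reductive elimination) installs the future C1 methyl group; the organozinc is too weakly basic to eliminate the β-silyloxy group.

Step 4
Reactants: 4 (R)-2-methyl-4-(triethylsilyloxy)cyclopent-2-en-1-one
Product: 6 1β-(hydroxymethyl)-1α-methyl-4β-(triethylsilyloxy)-5α-vinylcyclopentan-2-one, via bromomagnesium enolate 5 (not isolated)
Conditions: CH2=CHMgBr, CuBr·SMe2 (10 mol%), THF, −78 °C; then CH2O (monomeric, in THF), −78 °C; aq. NH4Cl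
Reagents that add atoms: vinylmagnesium bromide, C=C[Mg]Br; formaldehyde, C=O
Why: Copper-catalysed conjugate addition should deliver the vinyl group trans to the C4 silyloxy group (sets C5), and the regiodefined enolate 5 should be hydroxymethylated by formaldehyde trans to the new vinyl group (aldol trapping), which sets the quaternary C1 with C10 on the β face.

Step 5
Reactants: 6 1β-(hydroxymethyl)-1α-methyl-4β-(triethylsilyloxy)-5α-vinylcyclopentan-2-one
Product: 7 1β-(hydroxymethyl)-1α-methyl-4β-(triethylsilyloxy)-5α-vinylcyclopentan-2α-ol
Conditions: Me4NBH(OAc)3, MeCN/AcOH (1:1), −30 → −20 °C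
Reagents that add atoms: none
Why: Evans–Saksena reduction: the C10 hydroxyl exchanges onto boron and delivers hydride intramolecularly through a six-membered transition state to the β face of the C2 ketone, which should give the 2α-alcohol (cis to the C1 methyl group); an external hydride would have no such bias.

Step 6
Reactants: 7 1β-(hydroxymethyl)-1α-methyl-4β-(triethylsilyloxy)-5α-vinylcyclopentan-2α-ol
Product: 8 2α-hydroxy-1α-methyl-4β-(triethylsilyloxy)-5α-vinylcyclopentane-1β-carbaldehyde
Conditions: PhI(OAc)2, 2,2,6,6-tetramethylpiperidin-1-oxyl (10 mol%), CH2Cl2, rt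
Reagents that add atoms: none
Why: Oxoammonium-mediated oxidation is selective for the primary alcohol over the hindered secondary C2 alcohol; the aldehyde has no α-hydrogen and cannot epimerise.

Step 7
Reactants: 8 2α-hydroxy-1α-methyl-4β-(triethylsilyloxy)-5α-vinylcyclopentane-1β-carbaldehyde
Product: 9 2α-(tert-butyldimethylsilyloxy)-1α-methyl-4β-(triethylsilyloxy)-5α-vinylcyclopentane-1β-carbaldehyde
Conditions: t-BuMe2SiOTf, 2,6-lutidine, CH2Cl2, −78 → 0 °C
Reagents that add atoms: tert-butyldimethylsilyl trifluoromethanesulfonate, CC(C)(C)[Si](C)(C)OS(=O)(=O)C(F)(F)F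
Why: Silyl triflate silylation of the hindered C2 alcohol; the non-enolisable aldehyde tolerates the conditions, and this is the silyl ether that must last to the final step.

Step 8
Reactants: 9 2α-(tert-butyldimethylsilyloxy)-1α-methyl-4β-(triethylsilyloxy)-5α-vinylcyclopentane-1β-carbaldehyde
Product: 12 1β,5α-bis(1,3-dithian-2-yl)-2α-(tert-butyldimethylsilyloxy)-1α-methylcyclopentan-4β-ol, via dialdehyde 10 (not isolated), via bis-dithiane triethylsilyl ether 11 (not isolated)
Conditions: O3, CH2Cl2, −78 °C; PPh3, −78 °C → rt; then HS(CH2)3SH, BF3·OEt2 (excess), −40 → 0 °C; then MeOH, 0 °C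
Reagents that add atoms: ozone, [O-][O+]=O; propane-1,3-dithiol, SCCCS
Why: Ozonolysis cuts C6=C7 to the C6 aldehyde, and the sensitive 1,4-dialdehyde 10 is converted at once into the bis-dithiane 11 by Lewis-acid dithioacetalisation; methanol added to the same acidic mixture should cleave the labile triethylsilyl ether while the hindered C2 tert-butyldimethylsilyl ether stays. C1 is quaternary and the trans arrangement at C5 is the favoured one, so the ring stereochemistry should hold.

Step 9
Reactants: 12 1β,5α-bis(1,3-dithian-2-yl)-2α-(tert-butyldimethylsilyloxy)-1α-methylcyclopentan-4β-ol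
Product: 13 1β,5α-bis(1,3-dithian-2-yl)-2α-(tert-butyldimethylsilyloxy)-1α-methylcyclopentan-4-one
Conditions: (COCl)2, DMSO, CH2Cl2, −78 °C; Et3N, −78 → −20 °C
Reagents that add atoms: none
Why: Swern oxidation of the secondary C4 alcohol; thioacetals tolerate activated dimethyl sulfoxide at low temperature, and the only epimerisable centre (C5) already has the favoured trans arrangement.

Step 10
Reactants: 13 1β,5α-bis(1,3-dithian-2-yl)-2α-(tert-butyldimethylsilyloxy)-1α-methylcyclopentan-4-one
Product: 14 1β,5α-bis(1,3-dithian-2-yl)-2α-(tert-butyldimethylsilyloxy)-4β-isopropyl-1α-methylcyclopentan-4α-ol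
Conditions: i-PrMgCl, CeCl3 (anhydrous), THF, −78 → 0 °C
Reagents that add atoms: isopropylmagnesium chloride, CC(C)[Mg]Cl
Why: Organocerium 1,2-addition suppresses enolisation and β-hydride reduction of the hindered ketone; the reagent should enter from the β face, anti to the adjacent α-oriented C5 dithianyl group and away from the α-oriented C2 silyloxy and C1 methyl groups, which places isopropyl β and hydroxyl α at C4.

Step 11
Reactants: 14 1β,5α-bis(1,3-dithian-2-yl)-2α-(tert-butyldimethylsilyloxy)-4β-isopropyl-1α-methylcyclopentan-4α-ol
Product: 15 1β,5α-bis(1,3-dithian-2-yl)-2α-(tert-butyldimethylsilyloxy)-4β-isopropyl-1α-methyl-4α-(trimethylsilyloxy)cyclopentane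
Conditions: Me3SiOTf, 2,6-lutidine, CH2Cl2, −78 → 0 °C
Reagents that add atoms: trimethylsilyl trifluoromethanesulfonate, C[Si](C)(C)OS(=O)(=O)C(F)(F)F
Why: Silyl triflate silylation of the tertiary alcohol; the trimethylsilyl ether is installed last, only keeps O4 from acting as a competing nucleophile in the next step, and is later removed under conditions that leave the C2 silyl ether untouched.

Step 12
Reactants: 15 1β,5α-bis(1,3-dithian-2-yl)-2α-(tert-butyldimethylsilyloxy)-4β-isopropyl-1α-methyl-4α-(trimethylsilyloxy)cyclopentane; 16 3-chloro-2-(chloromethyl)prop-1-ene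
Product: 19 6,10-bis(propane-1,3-diyl dithioketal) of trans-fused (5β-H) 2α-(tert-butyldimethylsilyloxy)-4β-isopropyl-1α-methyl-8-methylene-4α-(trimethylsilyloxy)bicyclo[5.3.0]decane-6,10-dione, via dilithio bis-dithiane 17 (not isolated), via lithiated allylic chloride 18 (not isolated)
Conditions: t-BuLi (2.4 equiv), THF/HMPA (10:1), −78 °C, 1 h; then 16 (1.05 equiv) in THF, slow addition at high dilution, −78 → −20 °C
Reagents that add atoms: none
Why: Both dithiane C–H bonds are lithiated to give 17, one carbanion displaces an allylic chloride of 16 intermolecularly to give 18, and the other closes the seven-membered ring by a 7-exo-tet displacement of the second chloride, forming C6–C7 and C9–C10. The closest known reaction type is the Corey–Seebach alkylation of 2-lithio-1,3-dithianes, including ring formation from dilithiated bis-dithianes and α,ω-dihalides. No stereocentre is formed: the trans relation of the two dithianyl groups on C1 and C5 is carried unchanged into the trans ring fusion. Because 16 is symmetrical, SN2 and SN2′ attack give the same constitution in both alkylations, and 16 has no β-hydrogen, so neither allylic transposition nor E2 elimination is an issue. The step needs complete metalation of the neopentyl C10–H, so both carbanions are made before 16 is added and no base ever meets an allylic chloride. It also needs ring closure faster than intermolecular coupling, which the gauche disposition of the two trans substituents, dilution and slow addition should secure. O4 is masked so that no alkoxide competes, and HMPA keeps any 1,4 O-to-C silyl shift between O4 and the C6 carbanion on the side of the silyl ether (Brook direction).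

Step 13
Reactants: 19 6,10-bis(propane-1,3-diyl dithioketal) of trans-fused 2α-(tert-butyldimethylsilyloxy)-4β-isopropyl-1α-methyl-8-methylene-4α-(trimethylsilyloxy)bicyclo[5.3.0]decane-6,10-dione
Product: 21 trans-fused 2α-(tert-butyldimethylsilyloxy)-4α-hydroxy-4β-isopropyl-1α-methyl-8-methylenebicyclo[5.3.0]decane-6,10-dione, via dione trimethylsilyl ether 20 (not isolated)
Conditions: N-chlorosuccinimide, AgNO3, 2,6-lutidine, MeCN/H2O (4:1), 0 °C, 15 min; then citric acid, MeOH, 0 °C
Reagents that add atoms: water, O
Why: Silver-assisted oxidative hydrolysis of both thioketals through chlorosulfonium ions is fast at 0 °C and buffered, so the exocyclic alkene of the β,γ-unsaturated diketone 20 should not migrate and C5 should not epimerise; brief acid methanolysis then frees the tertiary O4–H from the trimethylsilyl ether only. Because 21 is a β-hydroxy ketone it is used at once.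

Step 14
Reactants: 21 trans-fused 2α-(tert-butyldimethylsilyloxy)-4α-hydroxy-4β-isopropyl-1α-methyl-8-methylenebicyclo[5.3.0]decane-6,10-dione
Product: 22 (6S)-2α-(tert-butyldimethylsilyloxy)-4α,6-dihydroxy-4β-isopropyl-1α-methyl-8-methylenebicyclo[5.3.0]decan-10-one (trans-fused)
Conditions: Me4NBH(OAc)3, MeCN/AcOH (1:1), −30 → −20 °C
Reagents that add atoms: none
Why: Evans–Saksena reduction: only the C6 ketone has a free β-hydroxyl, so only it is reduced. O4 and C6 are cis on the five-membered ring and the trans fusion fixes the sign of the O4–C4–C5–C6 torsion, so only one chair transition state is accessible; it delivers hydride to the face that gives the 6S alcohol, anti to the C4 hydroxyl.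

Step 15
Reactants: 22 (6S)-2α-(tert-butyldimethylsilyloxy)-4α,6-dihydroxy-4β-isopropyl-1α-methyl-8-methylenebicyclo[5.3.0]decan-10-one
Product: 23 (6S)-2α-(tert-butyldimethylsilyloxy)-4α,6-dihydroxy-4β-isopropyl-1α,8-dimethylbicyclo[5.3.0]dec-8-en-10-one (trans-fused)
Conditions: 1,8-diazabicyclo[5.4.0]undec-7-ene (0.2 equiv), CH2Cl2, rt
Reagents that add atoms: none
Why: Base-mediated isomerisation through the C9 dienolate moves the exocyclic alkene into conjugation with the only remaining ketone (C10) and gives the trisubstituted C8=C9 enone; C1 is quaternary, C6 is now a carbinol and O2 is silylated, so nothing can epimerise or undergo retro-aldol cleavage.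

Step 16
Reactants: 23 (6S)-2α-(tert-butyldimethylsilyloxy)-4α,6-dihydroxy-4β-isopropyl-1α,8-dimethylbicyclo[5.3.0]dec-8-en-10-one
Product: 24 (6S,10R)-2α-(tert-butyldimethylsilyloxy)-4β-isopropyl-1α,8-dimethylbicyclo[5.3.0]dec-8-ene-4α,6,10-triol (trans-fused)
Conditions: (S)-1-methyl-3,3-diphenyltetrahydro-1H,3H-pyrrolo[1,2-c][1,3,2]oxazaborole (1 equiv), BH3·SMe2, THF, −30 °C; MeOH
Reagents that add atoms: none
Why: Corey–Bakshi–Shibata reduction: with the quaternary C1 as the large and the alkenyl C9 as the small substituent, the (S)-oxazaborolidine–borane complex should deliver hydride to the Si face of C10 and give the 10R allylic alcohol by 1,2-reduction. Reagent control is chosen because the inherent facial bias of the hydroazulenone is uncertain.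

Step 17
Reactants: 24 (6S,10R)-2α-(tert-butyldimethylsilyloxy)-4β-isopropyl-1α,8-dimethylbicyclo[5.3.0]dec-8-ene-4α,6,10-triol
Product: 25 (6S,10R)-2α-(tert-butyldimethylsilyloxy)-4α-hydroxy-4β-isopropyl-1α,8-dimethylbicyclo[5.3.0]dec-8-ene-6,10-diyl bis[(Z)-2-methylbut-2-enoate] (trans-fused)
Conditions: (Z)-2-methylbut-2-enoic acid, 2,4,6-trichlorobenzoyl chloride, Et3N, toluene, rt; then 24, 80 °C
Reagents that add atoms: angelic acid [(Z)-2-methylbut-2-enoic acid], C/C=C(/C)C(=O)O
Why: Yamaguchi-type esterification through the mixed anhydride, run without a nucleophilic catalyst, should acylate both secondary hydroxyls with retention of the (Z)-alkene geometry; the tertiary O4–H is too hindered to react and O2 is still silylated.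

Step 18
Reactants: 25 (6S,10R)-2α-(tert-butyldimethylsilyloxy)-4α-hydroxy-4β-isopropyl-1α,8-dimethylbicyclo[5.3.0]dec-8-ene-6,10-diyl bis[(Z)-2-methylbut-2-enoate]
Product: 26 (1R,2R,4R,5S,6S,10R)-2,4-dihydroxy-4-isopropyl-1,8-dimethylbicyclo[5.3.0]dec-8-ene-6,10-diyl bis[(Z)-2-methylbut-2-enoate] (target numbering; CNP0249167.2)
Conditions: HF·pyridine, pyridine, THF, 0 °C → rt
Reagents that add atoms: none
Why: Fluoride cleavage of the silyl ether under buffered acidic conditions avoids the basic conditions that would cause acyl migration to O2 or angelate-to-tiglate isomerisation, and should give the target.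

## Compound list

1 | (R)-4-hydroxycyclopent-2-en-1-one | O=C1C=C[C@H](O)C1 | starting material
2 | (R)-4-(triethylsilyloxy)cyclopent-2-en-1-one | O=C1C=C[C@H](O[Si](CC)(CC)CC)C1 | intermediate
3 | (R)-2-iodo-4-(triethylsilyloxy)cyclopent-2-en-1-one | O=C1C(I)=C[C@H](O[Si](CC)(CC)CC)C1 | intermediate
4 | (R)-2-methyl-4-(triethylsilyloxy)cyclopent-2-en-1-one | CC1=C[C@H](O[Si](CC)(CC)CC)CC1=O | intermediate
5 | bromomagnesium C1=C2 enolate of 1-methyl-4β-(triethylsilyloxy)-5α-vinylcyclopentan-2-one | C=C[C@H]1[C@H](O[Si](CC)(CC)CC)CC(O[Mg]Br)=C1C | intermediate
6 | 1β-(hydroxymethyl)-1α-methyl-4β-(triethylsilyloxy)-5α-vinylcyclopentan-2-one | C=C[C@H]1[C@H](O[Si](CC)(CC)CC)CC(=O)[C@]1(C)CO | intermediate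
7 | 1β-(hydroxymethyl)-1α-methyl-4β-(triethylsilyloxy)-5α-vinylcyclopentan-2α-ol | C=C[C@H]1[C@H](O[Si](CC)(CC)CC)C[C@@H](O)[C@]1(C)CO | intermediate
8 | 2α-hydroxy-1α-methyl-4β-(triethylsilyloxy)-5α-vinylcyclopentane-1β-carbaldehyde | C=C[C@H]1[C@H](O[Si](CC)(CC)CC)C[C@@H](O)[C@]1(C)C=O | intermediate
9 | 2α-(tert-butyldimethylsilyloxy)-1α-methyl-4β-(triethylsilyloxy)-5α-vinylcyclopentane-1β-carbaldehyde | C=C[C@H]1[C@H](O[Si](CC)(CC)CC)C[C@@H](O[Si](C)(C)C(C)(C)C)[C@]1(C)C=O | intermediate
10 | 2α-(tert-butyldimethylsilyloxy)-1α-methyl-4β-(triethylsilyloxy)cyclopentane-1β,5α-dicarbaldehyde | O=C[C@H]1[C@H](O[Si](CC)(CC)CC)C[C@@H](O[Si](C)(C)C(C)(C)C)[C@]1(C)C=O | intermediate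
11 | 1β,5α-bis(1,3-dithian-2-yl)-2α-(tert-butyldimethylsilyloxy)-1α-methyl-4β-(triethylsilyloxy)cyclopentane | S1CCCSC1[C@H]2[C@H](O[Si](CC)(CC)CC)C[C@@H](O[Si](C)(C)C(C)(C)C)[C@]2(C)C3SCCCS3 | intermediate
12 | 1β,5α-bis(1,3-dithian-2-yl)-2α-(tert-butyldimethylsilyloxy)-1α-methylcyclopentan-4β-ol | S1CCCSC1[C@H]2[C@H](O)C[C@@H](O[Si](C)(C)C(C)(C)C)[C@]2(C)C3SCCCS3 | intermediate
13 | 1β,5α-bis(1,3-dithian-2-yl)-2α-(tert-butyldimethylsilyloxy)-1α-methylcyclopentan-4-one | S1CCCSC1[C@H]2C(=O)C[C@@H](O[Si](C)(C)C(C)(C)C)[C@]2(C)C3SCCCS3 | intermediate
14 | 1β,5α-bis(1,3-dithian-2-yl)-2α-(tert-butyldimethylsilyloxy)-4β-isopropyl-1α-methylcyclopentan-4α-ol | S1CCCSC1[C@H]2[C@](O)(C(C)C)C[C@@H](O[Si](C)(C)C(C)(C)C)[C@]2(C)C3SCCCS3 | intermediate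
15 | 1β,5α-bis(1,3-dithian-2-yl)-2α-(tert-butyldimethylsilyloxy)-4β-isopropyl-1α-methyl-4α-(trimethylsilyloxy)cyclopentane | S1CCCSC1[C@H]2[C@](O[Si](C)(C)C)(C(C)C)C[C@@H](O[Si](C)(C)C(C)(C)C)[C@]2(C)C3SCCCS3 | intermediate
16 | 3-chloro-2-(chloromethyl)prop-1-ene | ClCC(=C)CCl | starting material
17 | C6,C10-dilithio derivative of 15 | [Li]C1(SCCCS1)[C@H]2[C@](O[Si](C)(C)C)(C(C)C)C[C@@H](O[Si](C)(C)C(C)(C)C)[C@]2(C)C3([Li])SCCCS3 | intermediate
18 | C6-[2-(chloromethyl)allyl], C10-lithio derivative of 15 | ClCC(=C)CC1(SCCCS1)[C@H]2[C@](O[Si](C)(C)C)(C(C)C)C[C@@H](O[Si](C)(C)C(C)(C)C)[C@]2(C)C3([Li])SCCCS3 | intermediate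
19 | 6,10-bis(propane-1,3-diyl dithioketal) of trans-fused 2α-(tert-butyldimethylsilyloxy)-4β-isopropyl-1α-methyl-8-methylene-4α-(trimethylsilyloxy)bicyclo[5.3.0]decane-6,10-dione | C=C1CC2(SCCCS2)[C@H]3[C@](O[Si](C)(C)C)(C(C)C)C[C@@H](O[Si](C)(C)C(C)(C)C)[C@]3(C)C4(SCCCS4)C1 | intermediate
20 | trans-fused 2α-(tert-butyldimethylsilyloxy)-4β-isopropyl-1α-methyl-8-methylene-4α-(trimethylsilyloxy)bicyclo[5.3.0]decane-6,10-dione | O=C1CC(=C)CC(=O)[C@@]2(C)[C@H](O[Si](C)(C)C(C)(C)C)C[C@@](O[Si](C)(C)C)(C(C)C)[C@H]12 | intermediate
21 | trans-fused 2α-(tert-butyldimethylsilyloxy)-4α-hydroxy-4β-isopropyl-1α-methyl-8-methylenebicyclo[5.3.0]decane-6,10-dione | O=C1CC(=C)CC(=O)[C@@]2(C)[C@H](O[Si](C)(C)C(C)(C)C)C[C@@](O)(C(C)C)[C@H]12 | intermediate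
22 | (6S)-2α-(tert-butyldimethylsilyloxy)-4α,6-dihydroxy-4β-isopropyl-1α-methyl-8-methylenebicyclo[5.3.0]decan-10-one | O[C@H]1CC(=C)CC(=O)[C@@]2(C)[C@H](O[Si](C)(C)C(C)(C)C)C[C@@](O)(C(C)C)[C@H]12 | intermediate
23 | (6S)-2α-(tert-butyldimethylsilyloxy)-4α,6-dihydroxy-4β-isopropyl-1α,8-dimethylbicyclo[5.3.0]dec-8-en-10-one | O[C@H]1CC(C)=CC(=O)[C@@]2(C)[C@H](O[Si](C)(C)C(C)(C)C)C[C@@](O)(C(C)C)[C@H]12 | intermediate
24 | (6S,10R)-2α-(tert-butyldimethylsilyloxy)-4β-isopropyl-1α,8-dimethylbicyclo[5.3.0]dec-8-ene-4α,6,10-triol | O[C@H]1CC(C)=C[C@@H](O)[C@@]2(C)[C@H](O[Si](C)(C)C(C)(C)C)C[C@@](O)(C(C)C)[C@H]12 | intermediate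
25 | (6S,10R)-2α-(tert-butyldimethylsilyloxy)-4α-hydroxy-4β-isopropyl-1α,8-dimethylbicyclo[5.3.0]dec-8-ene-6,10-diyl bis[(Z)-2-methylbut-2-enoate] | C/C=C(/C)C(=O)O[C@H]1CC(C)=C[C@@H](OC(=O)/C(C)=C\C)[C@@]2(C)[C@H](O[Si](C)(C)C(C)(C)C)C[C@@](O)(C(C)C)[C@H]12 | intermediate
26 | (1R,2R,4R,5S,6S,10R)-2,4-dihydroxy-4-isopropyl-1,8-dimethylbicyclo[5.3.0]dec-8-ene-6,10-diyl bis[(Z)-2-methylbut-2-enoate] | C/C=C(/C)C(=O)O[C@H]1CC(C)=C[C@@H](OC(=O)/C(C)=C\C)[C@@]2(C)[C@H](O)C[C@@](O)(C(C)C)[C@H]12 | target

## Step count and least certain steps

Total step count: 18. Longest linear sequence: 18 steps (1 to 26); 16 is used as purchased.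

Step 12 (key step). The most likely failure is incomplete second metalation at the neopentyl C10–H, which is shielded by the C1 methyl and C2 silyloxy groups and sits next to an existing carbanion. Mono-alkylation would then be followed by intermolecular coupling or proton transfer instead of ring closure. The fallback sets out from 15 and returns at 19, and reverses polarity at only one carbon. Mono-lithiation of 15 (t-BuLi, 1.05 equiv) and alkylation with 2-(chloromethyl)-3-(trimethylsilyl)prop-1-ene would give the C6-[2-(trimethylsilylmethyl)allyl] bis-dithiane F1 (drawn for alkylation at C6). Hydride abstraction from the remaining dithiane C–H with Ph3CBF4 would generate a 1,3-dithian-2-ylium ion, which the allylsilane captures intramolecularly (Hosomi–Sakurai-type addition). This closes the same seven-membered ring with the same exocyclic methylene, so whichever dithiane is alkylated first the sequence converges on 19.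

Step 16. The most likely failure is poor facial selectivity. The inherent bias of the ketone may oppose the reagent, since the C1 methyl group stands almost perpendicular to the enone plane, and borane bound to the free C6 and C4 hydroxyls may deliver hydride on its own. The fallback sets out from 23 and returns at 25, and uses substrate control with inversion. The C6 hydroxyl of 23 is first acylated alone under the mixed-anhydride conditions of step 17 to give the 6-angelate enone F2. Luche reduction (NaBH4, CeCl3·7H2O, MeOH) then follows the substrate bias. If it gives the 10S allylic alcohol F3, Mitsunobu esterification with angelic acid (PPh3, diisopropyl azodicarboxylate) would invert C10 and install the second ester to give 25. The 10R alcohol, if formed instead, would simply be acylated as in step 17.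

Step 17. The most likely failure is incomplete acylation of the two hindered carbinols at a temperature the angelate survives, or isomerisation of angelate to tiglate when the reaction is forced. The fallback sets out from 24 and returns at 25, and builds the (Z)-alkenes on the substrate. Acylation of 24 with 2-[bis(2,2,2-trifluoroethoxy)phosphoryl]propanoic acid (N,N'-dicyclohexylcarbodiimide, 4-(dimethylamino)pyridine) would give the bis(phosphonopropanoate) F4. Still–Gennari olefination with acetaldehyde (KN(SiMe3)2, 18-crown-6, THF, −78 °C) would then form both (Z)-2-methylbut-2-enoates and give 25.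

Step 10. The most likely failure is enolisation of the ketone or β-hydride transfer from the secondary organometallic, with erosion of facial selectivity by the β-oriented C1 dithianyl group. The fallback sets out from 13 and returns at 14, and uses an sp2 nucleophile that has no β-hydrogen and is smaller. Isopropenylmagnesium bromide with CeCl3 would give the isopropenyl carbinol F5. Its 1,1-disubstituted alkene would be saturated with diimide (2-nitrobenzenesulfonohydrazide, Et3N), a reduction that tolerates thioacetals, to give 14.

Step 4. The most likely failure is incomplete capture of the hindered tetrasubstituted enolate by formaldehyde, or retro-aldol loss of the hydroxymethyl group on warming. The fallback sets out from 4 and returns at 6, and separates the two events. Conjugate addition in the presence of Me3SiCl would give the trimethylsilyl enol ether F6, which is isolated and hydroxymethylated with aqueous formaldehyde under Yb(OTf)3 catalysis (Mukaiyama aldol) to give 6.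

## Further compounds

F1 | step 12 | C6-[2-(trimethylsilylmethyl)allyl] derivative of 15 | C[Si](C)(C)CC(=C)CC1(SCCCS1)[C@H]2[C@](O[Si](C)(C)C)(C(C)C)C[C@@H](O[Si](C)(C)C(C)(C)C)[C@]2(C)C3SCCCS3
F2 | step 16 | (6S)-2α-(tert-butyldimethylsilyloxy)-4α-hydroxy-4β-isopropyl-1α,8-dimethyl-10-oxobicyclo[5.3.0]dec-8-en-6-yl (Z)-2-methylbut-2-enoate | C/C=C(/C)C(=O)O[C@H]1CC(C)=CC(=O)[C@@]2(C)[C@H](O[Si](C)(C)C(C)(C)C)C[C@@](O)(C(C)C)[C@H]12
F3 | step 16 | (6S,10S)-2α-(tert-butyldimethylsilyloxy)-4α,10-dihydroxy-4β-isopropyl-1α,8-dimethylbicyclo[5.3.0]dec-8-en-6-yl (Z)-2-methylbut-2-enoate | C/C=C(/C)C(=O)O[C@H]1CC(C)=C[C@H](O)[C@@]2(C)[C@H](O[Si](C)(C)C(C)(C)C)C[C@@](O)(C(C)C)[C@H]12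
F4 | step 17 | 6,10-bis{2-[bis(2,2,2-trifluoroethoxy)phosphoryl]propanoate} of 24 | CC(C(=O)O[C@H]1CC(C)=C[C@@H](OC(=O)C(C)P(=O)(OCC(F)(F)F)OCC(F)(F)F)[C@@]2(C)[C@H](O[Si](C)(C)C(C)(C)C)C[C@@](O)(C(C)C)[C@H]12)P(=O)(OCC(F)(F)F)OCC(F)(F)F
F5 | step 10 | 1β,5α-bis(1,3-dithian-2-yl)-2α-(tert-butyldimethylsilyloxy)-1α-methyl-4β-(prop-1-en-2-yl)cyclopentan-4α-ol | S1CCCSC1[C@H]2[C@](O)(C(C)=C)C[C@@H](O[Si](C)(C)C(C)(C)C)[C@]2(C)C3SCCCS3
F6 | step 4 | 1-methyl-4β-(triethylsilyloxy)-2-(trimethylsilyloxy)-5α-vinylcyclopent-1-ene | C=C[C@H]1[C@H](O[Si](CC)(CC)CC)CC(O[Si](C)(C)C)=C1C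
A1 | alternative 1 | trans-fused C10 enone with C4 tertiary alcohol, 6-O-p-methoxybenzyl and 2-O-tert-butyldimethylsilyl groups | COc1ccc(CO[C@H]2CC(C)=CC(=O)[C@@]3(C)[C@H](O[Si](C)(C)C(C)(C)C)C[C@@](O)(C(C)C)[C@H]23)cc1
A2 | alternative 1 | ten-membered carbocycle with cis C4,C5-epoxide, C8=C9–C10(OSiEt3)=C1 dienol ether, 6-O-p-methoxybenzyl and 2-O-tert-butyldimethylsilyl groups | COc1ccc(CO[C@H]3C/C(C)=C\C(O[Si](CC)(CC)CC)=C(C)/[C@H](O[Si](C)(C)C(C)(C)C)C[C@]4(C(C)C)O[C@H]34)cc1
A3 | alternative 2 | trans-fused β-hydroxy ketone with C4 tertiary alcohol, C6 ketone, saturated C8 methyl, 2-O-tert-butyldimethylsilyl and 10-O-triethylsilyl groups | O=C1C[C@H](C)C[C@@H](O[Si](CC)(CC)CC)[C@@]2(C)[C@H](O[Si](C)(C)C(C)(C)C)C[C@@](O)(C(C)C)[C@H]12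
A4 | alternative 2 | cycloheptanone (C6 ketone) with C1 methyl, C8 methyl, 10-O-triethylsilyl group and the side chain C2(O-tert-butyldimethylsilyl)–C3–C4(=O)–isopropyl on C1 | O=C1C[C@H](C)C[C@@H](O[Si](CC)(CC)CC)[C@](C)(C1)[C@H](O[Si](C)(C)C(C)(C)C)CC(=O)C(C)C
A5 | alternative 3 | bicyclo[5.3.0]decadienone with C4 ketone, C5=C6 and C8=C9 alkenes, C8 methyl ester, 10-O-tert-butyldimethylsilyl and 2-O-tert-butyldiphenylsilyl groups | C1=C2C(=O)C[C@@H](O[Si](c3ccccc3)(c3ccccc3)C(C)(C)C)[C@]2(C)[C@H](O[Si](C)(C)C(C)(C)C)C=C(C(=O)OC)C1
A6 | alternative 3 | methyl (E)-4-(tert-butyldimethylsilyloxy)-2-diazobut-3-enoate | COC(=O)C(=[N+]=[N-])/C=C/O[Si](C)(C)C(C)(C)C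
A7 | alternative 3 | (R)-4-(tert-butyldiphenylsilyloxy)-3-methyl-2-vinylcyclopent-2-en-1-one | C=CC1=C(C)[C@H](O[Si](c2ccccc2)(c2ccccc2)C(C)(C)C)CC1=O
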